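Remark on the chemistry (numbering): ring positions carry labdane numbers throughout (ring A = C1–C5 and C10, ring B = C5–C10, C17 on C8, C18/C19 on C4, C20 on C10, side chain C11–C16); β means the face of the C10 methyl group, α the opposite face.

Remark on the chemistry (catalyst sense): the (R)-configured oxazaborolidinium catalyst is assigned to the required 10β-methyl adduct by analogy with the facial preference of this catalyst class for s-trans enoates and quinones; its mirror image is equally available and would be used if the sense proved opposite.

## Analysis of the target

The target, 6β,7α-diacetoxylabda-8,13Z-dien-15-ol, is a labdane: a trans-fused decalin with a gem-dimethyl group on C4, an angular methyl on C10, and a tetrasubstituted C8=C9 alkene that carries the C17 methyl and the C11–C16 side chain, which ends in a Z-configured trisubstituted allylic alcohol. Four contiguous stereocentres sit on C10, C5, C6 and C7: the quaternary C10 (β-methyl), C5 (α-hydrogen, hence the trans fusion), the 6β acetate (axial, syn to the β-methyl groups on C4 and C10) and the 7α acetate (pseudo-axial and allylic), so the two acetates are trans-diaxial. The sensitive groups are the allylic C7 acetate (ionisation, transposition, acyl migration), the two esters beside a free primary alcohol (three oxygens that must be told apart) and the Z alkene, which must not isomerise. The hard points are the enantioselective construction of the quaternary C10 next to a tetrasubstituted alkene, the crowded 6β oxygen, and the attachment of the side chain to the hindered C9. The plan rests on the fact that ring B is substituted exactly like a quinone: the six ring carbons of 2,6-dimethyl-1,4-benzoquinone (1) are C5–C10, its methyl groups are C17 and C20, and its oxygens sit on C6 (kept) and C9 (a handle for the side chain). The rest of ring A, C1–C4 with both C4 methyls, is 4-methylpenta-1,3-diene (2), so only the bonds C1–C10 and C4–C5 are needed to build the bicyclic core.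

## Retrosynthetic reasoning

**Acetates and the C15 hydroxyl (22 ⇐ 21 ⇐ 20).** The two acetyl C–O bonds and one Si–O bond are cut last. The primary C15 hydroxyl is more reactive than the two secondary ones, so it stays silylated until diol 20 has been acetylated to 21. The forward steps must acylate a hindered axial alcohol and then remove a silyl ether without touching esters.

**The C6 and C7 oxygens (20 ⇐ 19 ⇐ 17).** Both oxygen-bearing centres are traced to one ketone at C6. The C6–H bond comes from hydride addition and the C7–O bond from oxidation of the C6 enolate 18. This is chosen over a dihydroxylation of a C6=C7 alkene because that would give a cis diol. Here the β face of ring B is covered by the 4β and 10β methyl groups, so both reagents come from the α face and the trans-diaxial 6β,7α pattern results.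

**The C9–C11 bond (17 ⇐ 16 ⇐ 9 + 15).** Cutting between ring and side chain makes the route convergent. C9 is a carbonyl carbon in the bicyclic precursor, so it can become an sp2 electrophile, the enol triflate 9, whose formation also creates the C8=C9 alkene. The side chain arrives as the primary alkylborane 15. The forward coupling has to work at a carbon flanked by a quaternary centre and a methyl-bearing alkene carbon.

**The side chain (15 ⇐ 14 ⇐ 13 ⇐ 12 ⇐ 10).** The C11–C12 unit is added as a vinyl group to the Z iodide 13, and the iodide comes from anti addition of hydride and a metal across the triple bond of 10 through the cyclic alkenylaluminate 11. This sets the Z geometry before the fragment meets the core, where it could no longer be corrected.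

**Telling the two carbonyls apart (9 ⇐ 7 ⇐ 5).** Dione 5 has two ketones. The C6 ketone has the only α-methylene group (C7), so kinetic enolisation to 6 and silylation give 7. This masks C6 in a form that later returns the ketone, and leaves C8–H as the only acidic hydrogen for triflation through dienolate 8.

**Saturation and ring fusion (5 ⇐ 4 ⇐ 3).** Both alkenes of 4 are hydrogenated; the C8 centre formed is lost again at the triflate stage. The trans fusion of 4 is reached from the cis adduct 3 by inverting C5, the only enolisable ring-fusion carbon.

**The key disconnection (3 ⇐ 1 + 2).** Cutting C1–C10 and C4–C5 removes ring A, two skeletal bonds and both ring-fusion stereocentres in one step and leads to two purchased compounds. The forward cycloaddition must take place at a methyl-bearing alkene of 1 with the unsubstituted diene terminus bonding to C10, and on one face only.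

## Alternatives that were turned down

**Alternative 1: nitroalkene double Michael cascade.**
- Disconnection: C5–C10 and C6–C7, so both rings come from the acyclic nitro-enone A2.
- Forward key step: a secondary amine turns the ketone of A2 into its C10 enamine, which adds to the nitroalkene carbon C5 (closing ring A). The C6 nitronate then adds to C7 of the isopropenyl ketone (closing ring B) to give the nitro ketone A1.
- For: both rings and the C5/C10 relationship form in one operation. The trans fusion and a saturated ring A are obtained directly, so no epimerisation or hydrogenation is needed, and a Nef reaction on A1 would give dione 5. On these points it is stronger than the chosen route.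
- Against: the enamine has to form at a ketone that is α-branched on one side and conjugated on the other. It must then make a quaternary carbon by attacking a nitroalkene carbon that sits next to the quaternary C4. The amine can add to the enone instead, and enamines of α-branched ketones give poor control of geometry and therefore of the quaternary centre. A2 itself would need a linear synthesis of roughly six steps.
- Comparison: the chosen route reaches 5 in three steps from two purchased compounds and relies on a catalyst class with a defined binding model for quinones.

**Alternative 2: Ireland–Claisen ring contraction of a cyclogeranyl δ-lactone.**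
- Disconnection: C9–C10, with ring A bought intact.
- Forward key step: the silyl ketene acetal of lactone A4 rearranges through a boat [3,3] transition state. This forms C9–C10, moves the alkene to C5=C6 and contracts the lactone to ring B, giving acid A3 with C11 attached.
- For: the quaternary C10 is made by intramolecular chirality transfer, a dependable way to form congested C–C bonds, and C11 is already bonded to C9. On that bond it is stronger than the chosen route, which needs a hindered cross-coupling.
- Against: A3 has the wrong functional pattern in ring B. It has no oxygen at C6 or C7, and its C5=C6 alkene does not lead directly to a 5α-H, 6β,7α-dioxygenated array. C8 and C9 are sp3 stereocentres that must be destroyed to make the tetrasubstituted alkene. The C11 acid needs reduction and a five-carbon extension. The boat transition state forced by the small ring makes the C9/C10 relationship less secure, and enantiopure A4 needs its own asymmetric synthesis.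
- Comparison: the chosen cycloaddition places oxygen on C6 and a carbonyl on C9 from the start, which saves the redox steps that A3 would require.

**Alternative 3: asymmetric Diels–Alder of a cyclogeranyl siloxydiene with but-2-ynal.**
- Disconnection: C7–C8 and C9–C10, so ring B is formed on a preformed ring A.
- Forward key step: but-2-ynal A7, activated by a chiral oxazaborolidinium Lewis acid, adds across the diene C10=C5–C6=C7 of siloxydiene A6 to give dienal A5.
- For: A5 already has the C8=C9 alkene with C17 and C11 attached, the C6 oxygen as a silyl enol ether and a saturated ring A. It would save the hydrogenation, the enol triflate and the cross-coupling at C9. In ring-B unsaturation it is stronger than the chosen route.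
- Against: the diene terminus C10 is fully substituted, and the 2,6,6-trimethylcyclohexenyl unit holds the siloxyvinyl group well out of conjugation, so the s-cis diene is poorly populated and hindered exactly where the quaternary centre must form. A rod-shaped ynal offers the catalyst little to discriminate between faces. C5 is sp2 in A5, so the 5α hydrogen still has to be set by a protonation. C11 arrives as an aldehyde although the target needs CH2 there, which costs three or four steps (olefination and a chemoselective reduction beside two other alkenes, or reduction, activation and allylic coupling).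
- Comparison: the chosen route pairs a doubly activated dienophile with an unhindered diene terminus, uses purchased partners, and attaches the whole side chain in one bond-forming operation.

Key step: step 1

## Route

Step 1
Reactants: 1 2,6-dimethyl-1,4-benzoquinone; 2 4-methylpenta-1,3-diene
Product: 3 cis-fused cycloadduct, 4,4,8,10-tetramethyl-Δ2,7-octalin-6,9-dione (10β-methyl; 5β-H), i.e. cis-2,5,5,8a-tetramethyl-4a,5,8,8a-tetrahydronaphthalene-1,4-dione
Conditions: (R)-3,3-diphenyl-1-(2-methylphenyl)tetrahydro-1H,3H-pyrrolo[1,2-c][1,3,2]oxazaborole (20 mol%), HN(SO2CF3)2 (17 mol%), 2 (4 equiv), CH2Cl2, −78 → −20 °C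
Reagents that add atoms: none
Why: This is a Lewis acid-catalysed Diels–Alder reaction of the kind established for oxazaborolidinium-activated 2,5- and 2,6-dialkyl-1,4-benzoquinones with substituted butadienes. The cationic boron binds the C6 carbonyl of 1, the only one whose lone pairs are flanked by hydrogens, and a contact between the adjacent ring C–H and the catalyst oxygen holds the quinone against one aryl group, so only the alkene between the bound carbonyl and a methyl-bearing carbon (C5=C10) is activated and only one of its faces is open. Bond formation is suprafacial on both partners but strongly asynchronous: the unsubstituted terminus C1 of 2 bonds first to the β carbon C10 and the gem-dimethyl terminus C4 then closes onto C5, at the limit a Michael addition followed by collapse of a tertiary allyl cation onto the boron enolate. Ring A is thereby closed as a six-membered ring by [4+2] addition (a 6-endo closure in the stepwise limit), and because both bonds form on the same face of the quinone the ring fusion is cis. C10 is set by the catalyst through the choice of quinone face, and C5 follows from the suprafacial addition and is corrected in step 2. The regiochemistry needed (C1 to C10, C4 to C5) is secured by the polarisation of the bound enone and of the diene, which also pairs each hindered carbon with an unhindered one, and the two methyl-bearing alkenes of 1 are equivalent by symmetry, so there is no site problem. The excess of diene and the temperature ramp answer the low s-cis population of 2, whose terminal Z methyl is the weak point of this step.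

Step 2
Reactants: 3 cis-fused cycloadduct
Product: 4 trans-fused enedione, 4,4,8,10-tetramethyl-Δ2,7-octalin-6,9-dione (10β-methyl; 5α-H)
Conditions: DBU (0.2 equiv), CH2Cl2, 0 → 23 °C
Reagents that add atoms: none
Why: Reversible deprotonation of C5–H, the only ring-fusion hydrogen and α to the C6 carbonyl, equilibrates the ring fusion through the cross-conjugated dienolate (thermodynamic epimerisation); C10 is quaternary, so it can neither invert nor allow aromatisation. The trans isomer, in which neither ring carries the quaternary C4 or the C9 carbonyl carbon as an axial substituent, is expected to predominate, and reprotonation from the α face, away from the 4β and 10β methyl groups, leads to it.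

Step 3
Reactants: 4 trans-fused enedione
Product: 5 trans-4,4,8,10-tetramethyldecalin-6,9-dione (10β-methyl; 5α-H; C8 epimers)
Conditions: H2 (1–3 atm), Pd/C (10 wt% Pd), EtOAc, 23 °C
Reagents that add atoms: none
Why: Heterogeneous catalytic hydrogenation with syn delivery of hydrogen reduces the electron-poor C7=C8 bond and the cis-disubstituted C2=C3 bond and leaves both ketones untouched. The new centre C8 is expected mainly as the 8β-methyl epimer (hydrogen from the α face, opposite the C10 methyl), but its configuration does not matter because C8 becomes sp2 again in step 5.

Step 4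
Reactants: 5 trans-4,4,8,10-tetramethyldecalin-6,9-dione
Product: 7 6-(tert-butyldimethylsilyloxy)-4,4,8,10-tetramethyl-Δ6-octalin-9-one (trans; C8 epimers), via potassium enolate 6 (not isolated)
Conditions: KN(SiMe3)2 (1.05 equiv), THF, −78 °C; t-BuMe2SiCl (1.2 equiv), −78 → 0 °C
Reagents that add atoms: tert-butyldimethylsilyl chloride, CC(C)(C)[Si](C)(C)Cl
Why: Kinetic enolisation followed by O-silylation: the bulky amide base removes a proton from the only α-methylene group (C7) and not from the α-methine positions C5 and C8, so one ketone of the 1,4-dione is converted regioselectively into its silyl enol ether. The C6 oxygen is masked in a form that later returns the ketone, and C5 is not deprotonated and keeps its configuration.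

Step 5
Reactants: 7 6-(tert-butyldimethylsilyloxy)-4,4,8,10-tetramethyl-Δ6-octalin-9-one
Product: 9 6-(tert-butyldimethylsilyloxy)-4,4,8,10-tetramethyl-Δ6,8-hexalin-9-yl trifluoromethanesulfonate (trans), via potassium dienolate 8 (not isolated)
Conditions: KN(SiMe3)2 (1.3 equiv), THF, −78 °C; PhN(SO2CF3)2 (1.3 equiv), −78 → 0 °C
Reagents that add atoms: N-phenylbis(trifluoromethanesulfonimide), O=S(=O)(N(c1ccccc1)S(=O)(=O)C(F)(F)F)C(F)(F)F
Why: Enolate O-triflation: C8–H is the only acidic hydrogen left (α to the C9 ketone and allylic to the enol ether), its removal planarises C8 and gives dienolate 8, and the triflimide transfers its sulfonyl group to the enolate oxygen. Both C8 epimers of 7 converge on one 2-triflyloxy-1,3-diene in which C9 is activated for coupling and C6 stays masked.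

Step 6
Reactants: 10 but-2-yn-1-ol
Product: 12 (2Z)-3-iodobut-2-en-1-ol, via sodium alkenylaluminate 11 (not isolated)
Conditions: NaAlH2(OCH2CH2OMe)2 (1.5 equiv), THF, 0 → 23 °C; I2 (2 equiv), THF, −78 → 0 °C
Reagents that add atoms: iodine, II
Why: Hydroxyl-directed trans-hydroalumination of a propargylic alcohol followed by iodinolysis: the oxygen-bound aluminium hydride delivers hydride to C14 and aluminium to C13 within a five-membered ring, so aluminium and the CH2O group are cis, and iodine replaces aluminium with retention. This fixes the Z geometry of the future C13=C14 bond.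

Step 7
Reactants: 12 (2Z)-3-iodobut-2-en-1-ol
Product: 13 tert-butyl{[(2Z)-3-iodobut-2-en-1-yl]oxy}diphenylsilane
Conditions: t-BuPh2SiCl (1.1 equiv), imidazole (2 equiv), CH2Cl2, 0 → 23 °C
Reagents that add atoms: tert-butyldiphenylsilyl chloride, CC(C)(C)[Si](Cl)(c1ccccc1)c1ccccc1
Why: Imidazole-promoted silylation of a primary alcohol. The tert-butyldiphenylsilyl ether is chosen because it survives the low-temperature fluoride cleavage of a silyl enol ether (step 10), strong base, borohydride and acylation, and can be removed at the end without touching acetates.

Step 8
Reactants: 13 tert-butyl{[(2Z)-3-iodobut-2-en-1-yl]oxy}diphenylsilane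
Product: 14 tert-butyl{[(2Z)-3-methylpenta-2,4-dien-1-yl]oxy}diphenylsilane
Conditions: Bu3SnCH=CH2 (1.2 equiv), PdCl2(MeCN)2 (5 mol%), DMF, 23 °C
Reagents that add atoms: tributyl(vinyl)stannane, C=C[Sn](CCCC)(CCCC)CCCC
Why: Stille coupling of an alkenyl iodide with a vinylstannane; oxidative addition and reductive elimination at the sp2 carbon proceed with retention, so the Z geometry is carried into the 1,3-diene and C11/C12 are added in one step.

Step 9
Reactants: 14 tert-butyl{[(2Z)-3-methylpenta-2,4-dien-1-yl]oxy}diphenylsilane; 9 6-(tert-butyldimethylsilyloxy)-4,4,8,10-tetramethyl-Δ6,8-hexalin-9-yl trifluoromethanesulfonate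
Product: 16 6-(tert-butyldimethylsilyloxy)-15-(tert-butyldiphenylsilyloxy)labda-6,8,13Z-triene, via alkylborane 15 (not isolated)
Conditions: 14 (1.5 equiv), 9-borabicyclo[3.3.1]nonane (1.6 equiv), THF, 0 → 23 °C; then 9, PdCl2(dppf) (10 mol%), AsPh3 (10 mol%), Cs2CO3 (3 equiv), DMF/H2O, 23 → 50 °C
Reagents that add atoms: none
Why: Hydroboration followed by B-alkyl Suzuki–Miyaura coupling: the dialkylborane adds only to the monosubstituted alkene of 14 with boron on the terminal carbon (C11), and the primary alkylborane 15 transfers its alkyl group to the alkenylpalladium species formed from triflate 9. Alkenyl triflates of the 2,6,6-trisubstituted cyclohexenyl type are established partners in this coupling, the wide-bite-angle diphosphine favours reductive elimination over β-hydride elimination, and the Z alkene and both silyl ethers are spectators.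

Step 10
Reactants: 16 6-(tert-butyldimethylsilyloxy)-15-(tert-butyldiphenylsilyloxy)labda-6,8,13Z-triene
Product: 17 15-(tert-butyldiphenylsilyloxy)labda-8,13Z-dien-6-one
Conditions: Bu4NF (1.05 equiv), AcOH (1.1 equiv), THF, −20 → 0 °C
Reagents that add atoms: none
Why: Fluoride cleavage of the silyl enol ether; the dienolate released is protonated under kinetic control at its α carbon C7 by the acetic acid buffer, which gives the β,γ-unsaturated ketone and leaves the tetrasubstituted C8=C9 bond in place. A silyl enol ether is cleaved far faster than the primary tert-butyldiphenylsilyl ether, hence one equivalent at low temperature.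

Step 11
Reactants: 17 15-(tert-butyldiphenylsilyloxy)labda-8,13Z-dien-6-one
Product: 19 15-(tert-butyldiphenylsilyloxy)-7α-hydroxylabda-8,13Z-dien-6-one, via potassium dienolate 18 (not isolated)
Conditions: KN(SiMe3)2 (1.15 equiv), THF, −78 °C; 2-(phenylsulfonyl)-3-phenyloxaziridine (1.5 equiv), −78 °C; AcOH, −78 °C
Reagents that add atoms: 2-(phenylsulfonyl)-3-phenyloxaziridine, O=S(=O)(N1OC1c1ccccc1)c1ccccc1
Why: α-Hydroxylation of a ketone enolate with an N-sulfonyloxaziridine: deprotonation occurs at C7, which is both α to the carbonyl and allylic, and dienolate 18 takes up the electrophilic oxygen at its α carbon, not at the fully substituted and shielded γ carbon C9. The oxidant approaches C7 from the α face, away from the 4β and 10β methyl groups that cover the β face of ring B, which sets the 7α hydroxyl, and the isolated alkenes do not react with this reagent. The cold acidic quench keeps the α-ketol from isomerising.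

Step 12
Reactants: 19 15-(tert-butyldiphenylsilyloxy)-7α-hydroxylabda-8,13Z-dien-6-one
Product: 20 15-(tert-butyldiphenylsilyloxy)labda-8,13Z-diene-6β,7α-diol
Conditions: NaBH4 (1.5 equiv), CeCl3·7H2O (1.2 equiv), MeOH, −78 → −40 °C
Reagents that add atoms: none
Why: Luche-type 1,2-reduction of the ketone: the β face of C6 is blocked by the two syn-axial methyl groups on C4 and C10, so hydride arrives from the α face and the new hydroxyl is 6β (axial), trans to the 7α hydroxyl. The cerium salt speeds the reduction at low temperature and keeps the medium from becoming basic enough to isomerise the α-ketol first.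

Step 13
Reactants: 20 15-(tert-butyldiphenylsilyloxy)labda-8,13Z-diene-6β,7α-diol
Product: 21 6β,7α-diacetoxy-15-(tert-butyldiphenylsilyloxy)labda-8,13Z-diene
Conditions: Ac2O (6 equiv), Et3N (8 equiv), DMAP (0.5 equiv), CH2Cl2, 23 → 40 °C
Reagents that add atoms: acetic anhydride, CC(=O)OC(C)=O
Why: Nucleophile-catalysed acylation of both secondary alcohols; the axial 6β hydroxyl is hindered, hence the excess of anhydride and mild warming, while the primary C15 oxygen is still silylated and cannot be acetylated.

Step 14
Reactants: 21 6β,7α-diacetoxy-15-(tert-butyldiphenylsilyloxy)labda-8,13Z-diene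
Product: 22 6β,7α-diacetoxylabda-8,13Z-dien-15-ol (CNP0187815.3)
Conditions: HF·pyridine, pyridine, THF, 0 → 23 °C
Reagents that add atoms: none
Why: Cleavage of the silyl ether with pyridine-buffered hydrogen fluoride, under which the secondary acetates, the allylic C7 acetate and the Z alkene are stable; this frees the C15 alcohol and gives the target.

## Compound list

1 | 2,6-dimethyl-1,4-benzoquinone | CC1=CC(=O)C=C(C)C1=O | starting material
2 | 4-methylpenta-1,3-diene | C=CC=C(C)C | starting material
3 | cis-fused cycloadduct, 4,4,8,10-tetramethyl-Δ2,7-octalin-6,9-dione (10β-methyl, 5β-H) | O=C1C=C(C)C(=O)[C@@]2(C)CC=CC(C)(C)[C@@H]12 | intermediate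
4 | trans-fused enedione, 4,4,8,10-tetramethyl-Δ2,7-octalin-6,9-dione (10β-methyl, 5α-H) | O=C1C=C(C)C(=O)[C@@]2(C)CC=CC(C)(C)[C@H]12 | intermediate
5 | trans-4,4,8,10-tetramethyldecalin-6,9-dione (10β-methyl, 5α-H; C8 epimer mixture, C8 left undefined) | O=C1CC(C)C(=O)[C@@]2(C)CCCC(C)(C)[C@H]12 | intermediate
6 | potassium C6 enolate of 5 (C6=C7; C8 epimer mixture) | [K+].[O-]C1=CC(C)C(=O)[C@@]2(C)CCCC(C)(C)[C@H]12 | intermediate (not isolated)
7 | 6-(tert-butyldimethylsilyloxy)-4,4,8,10-tetramethyl-Δ6-octalin-9-one (trans; C8 epimer mixture) | CC(C)(C)[Si](C)(C)OC1=CC(C)C(=O)[C@@]2(C)CCCC(C)(C)[C@H]12 | intermediate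
8 | potassium C9 dienolate of 7 | [K+].CC(C)(C)[Si](C)(C)OC1=CC(C)=C([O-])[C@@]2(C)CCCC(C)(C)[C@H]12 | intermediate (not isolated)
9 | 6-(tert-butyldimethylsilyloxy)-4,4,8,10-tetramethyl-Δ6,8-hexalin-9-yl trifluoromethanesulfonate (10β-methyl, 5α-H) | CC(C)(C)[Si](C)(C)OC1=CC(C)=C(OS(=O)(=O)C(F)(F)F)[C@@]2(C)CCCC(C)(C)[C@H]12 | intermediate
10 | but-2-yn-1-ol | CC#CCO | starting material
11 | sodium 2,2-bis(2-methoxyethoxy)-3-methyl-2,5-dihydro-1,2-oxaaluminol-2-uide (cyclic alkenylaluminate) | [Na+].CC1=CCO[Al-]1(OCCOC)OCCOC | intermediate (not isolated)
12 | (2Z)-3-iodobut-2-en-1-ol | C/C(I)=C/CO | intermediate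
13 | tert-butyl{[(2Z)-3-iodobut-2-en-1-yl]oxy}diphenylsilane | C/C(I)=C/CO[Si](c1ccccc1)(c1ccccc1)C(C)(C)C | intermediate
14 | tert-butyl{[(2Z)-3-methylpenta-2,4-dien-1-yl]oxy}diphenylsilane | C=C/C(C)=C\CO[Si](c1ccccc1)(c1ccccc1)C(C)(C)C | intermediate
15 | 9-[(3Z)-5-(tert-butyldiphenylsilyloxy)-3-methylpent-3-en-1-yl]-9-borabicyclo[3.3.1]nonane | CC(C)(C)[Si](OC/C=C(C)\CCB1C2CCCC1CCC2)(c1ccccc1)c1ccccc1 | intermediate (not isolated)
16 | 6-(tert-butyldimethylsilyloxy)-15-(tert-butyldiphenylsilyloxy)labda-6,8,13Z-triene | CC(C)(C)[Si](C)(C)OC1=CC(C)=C(CC/C(C)=C\CO[Si](c3ccccc3)(c3ccccc3)C(C)(C)C)[C@@]2(C)CCCC(C)(C)[C@H]12 | intermediate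
17 | 15-(tert-butyldiphenylsilyloxy)labda-8,13Z-dien-6-one | O=C1CC(C)=C(CC/C(C)=C\CO[Si](c3ccccc3)(c3ccccc3)C(C)(C)C)[C@@]2(C)CCCC(C)(C)[C@H]12 | intermediate
18 | potassium dienolate of 17 (O–C6=C7–C8=C9) | [K+].[O-]C1=CC(C)=C(CC/C(C)=C\CO[Si](c3ccccc3)(c3ccccc3)C(C)(C)C)[C@@]2(C)CCCC(C)(C)[C@H]12 | intermediate (not isolated)
19 | 15-(tert-butyldiphenylsilyloxy)-7α-hydroxylabda-8,13Z-dien-6-one | O=C1[C@@H](O)C(C)=C(CC/C(C)=C\CO[Si](c3ccccc3)(c3ccccc3)C(C)(C)C)[C@@]2(C)CCCC(C)(C)[C@H]12 | intermediate
20 | 15-(tert-butyldiphenylsilyloxy)labda-8,13Z-diene-6β,7α-diol | O[C@@H]1[C@@H](O)C(C)=C(CC/C(C)=C\CO[Si](c3ccccc3)(c3ccccc3)C(C)(C)C)[C@@]2(C)CCCC(C)(C)[C@H]12 | intermediate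
21 | 6β,7α-diacetoxy-15-(tert-butyldiphenylsilyloxy)labda-8,13Z-diene | CC(=O)O[C@@H]1[C@@H](OC(C)=O)C(C)=C(CC/C(C)=C\CO[Si](c3ccccc3)(c3ccccc3)C(C)(C)C)[C@@]2(C)CCCC(C)(C)[C@H]12 | intermediate
22 | 6β,7α-diacetoxylabda-8,13Z-dien-15-ol (CNP0187815.3) | CC(=O)O[C@@H]1[C@@H](OC(C)=O)C(C)=C(CC/C(C)=C\CO)[C@@]2(C)CCCC(C)(C)[C@H]12 | target

## Step count and least certain steps

Total step count: 14. Longest linear sequence: 11 steps (steps 1–5 and 9–14, from 1 and 2); the side-chain branch (steps 6–8, from 10) joins at step 9.

**Step 1 (key step).** The most likely failure is insufficient cycloaddition rate: the terminal Z methyl of 2 disfavours the s-cis conformer, so acid-induced oligomerisation of the diene can outrun the cycloaddition. A stepwise pathway or an uncatalysed background reaction could also erode the facial selectivity. The fallback gives up asymmetric induction in favour of resolution. It sets out from 1 and 2, which are combined under achiral promotion (BF3·OEt2 in CH2Cl2 at −40 °C, or 1.2 GPa without catalyst) to give the racemic cis adduct, that is 3 together with the mirror-image cis adduct F1. Epimerisation as in step 2 gives the racemic trans enedione, 4 together with the mirror-image trans enedione F2. Preparative chromatography on a chiral stationary phase (cellulose tris(3,5-dimethylphenylcarbamate)) then delivers 4, where the route is rejoined.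

**Step 2.** The risk is an unfavourable or incomplete equilibration. In the trans isomer the C6 carbonyl lies close to both C4 methyl groups, and the 4β and 10β methyls are syn-axial, so the energy gap to the cis isomer may be small. The fallback replaces thermodynamic by kinetic control. It sets out from 3, which is deprotonated at C5 with KN(SiMe3)2 in THF at −78 °C to give the potassium C5(6)-dienolate F3. A cold quench with acetic acid protonates C5 from the less hindered α face, opposite the two β methyl groups, and returns the route at 4.

**Step 9.** The risk is slow transmetalation and reductive elimination at the alkenylpalladium centre flanked by the quaternary C10 and the C8 methyl. This would let protodeboronation of 15, β-hydride elimination or hydrolysis of the triflate take over. The fallback moves the demanding bond formation to a small sp2 partner and reverses the roles in the alkyl coupling. It sets out from 9, which undergoes Stille vinylation (Bu3SnCH=CH2, Pd(PPh3)4, LiCl, THF, 65 °C) to the 9-vinyl triene F4. Hydroboration of its terminal alkene with 9-borabicyclo[3.3.1]nonane gives alkylborane F5. This is coupled with the unhindered Z iodide 13 (PdCl2(dppf), Cs2CO3, DMF/H2O) and comes back to the route at 16.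

**Step 11.** The risks are poor facial selectivity at C7, which is less directly shielded than C6, and base-induced isomerisation of the α-ketol alkoxide to the conjugated 6-hydroxy-7-ketone or its over-oxidation. The fallback oxidises the neutral silyl dienol ether instead of the enolate (Rubottom oxidation). It sets out from 16, which is treated with dimethyldioxirane (1.0 equiv, acetone/CH2Cl2, −78 °C). The bridging epoxidation transition state spans C6 and C7 and so feels the β-face shielding over C6; it should give the 6α,7α-silyloxy epoxide F6. Buffered fluoride (Bu4NF, AcOH, THF, −20 °C) opens F6 to the 7α-hydroxy ketone and returns the route at 19. One equivalent of oxidant at low temperature is used because the side-chain alkene and the C8=C9 bond are competing sites.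

## Further compounds

F1 | step 1 | mirror-image cis adduct (enantiomer of 3) | O=C1C=C(C)C(=O)[C@]2(C)CC=CC(C)(C)[C@H]12
F2 | step 1 | mirror-image trans enedione (enantiomer of 4) | O=C1C=C(C)C(=O)[C@]2(C)CC=CC(C)(C)[C@@H]12
F3 | step 2 | potassium C5(6)-dienolate of 3 | [K+].[O-]C1=C2C(C)(C)C=CC[C@]2(C)C(=O)C(C)=C1
F4 | step 9 | 6-(tert-butyldimethylsilyloxy)-9-ethenyl-4,4,8,10-tetramethyl-Δ6,8-hexalin (10β-methyl, 5α-H) | CC(C)(C)[Si](C)(C)OC1=CC(C)=C(C=C)[C@@]2(C)CCCC(C)(C)[C@H]12
F5 | step 9 | 9-{2-[6-(tert-butyldimethylsilyloxy)-4,4,8,10-tetramethyl-Δ6,8-hexalin-9-yl]ethyl}-9-borabicyclo[3.3.1]nonane | CC(C)(C)[Si](C)(C)OC1=CC(C)=C(CCB3C4CCCC3CCC4)[C@@]2(C)CCCC(C)(C)[C@H]12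
F6 | step 11 | 6β-(tert-butyldimethylsilyloxy)-6α,7α-epoxy-15-(tert-butyldiphenylsilyloxy)labda-8,13Z-diene | CC(C)(C)[Si](C)(C)O[C@@]14O[C@H]4C(C)=C(CC/C(C)=C\CO[Si](c3ccccc3)(c3ccccc3)C(C)(C)C)[C@@]2(C)CCCC(C)(C)[C@H]12
A1 | alternative 1 | trans-fused 6α-nitro-4,4,8α,10-tetramethyldecalin-9-one | [O-][N+](=O)[C@H]1C[C@@H](C)C(=O)[C@@]2(C)CCCC(C)(C)[C@H]12
A2 | alternative 1 | (9E)-2,4,8,8-tetramethyl-10-nitrodeca-1,9-dien-3-one | C=C(C)C(=O)C(C)CCCC(C)(C)/C=C/[N+](=O)[O-]
A3 | alternative 2 | drim-5-en-11-oic acid diastereomer (10β-methyl, 9α-carboxyl, 8α-methyl) | OC(=O)[C@@H]1[C@H](C)CC=C2C(C)(C)CCC[C@]12C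
A4 | alternative 2 | 4-methyl-6-(2,6,6-trimethylcyclohex-1-en-1-yl)oxan-2-one (δ-lactone) | O=C1C[C@H](C)C[C@H](O1)C2=C(C)CCCC2(C)C
A5 | alternative 3 | 6-(triisopropylsilyloxy)drima-5,8-dien-11-al (10β-methyl) | O=CC1=C(C)CC(O[Si](C(C)C)(C(C)C)C(C)C)=C2C(C)(C)CCC[C@]12C
A6 | alternative 3 | triisopropyl{[1-(2,6,6-trimethylcyclohex-1-en-1-yl)ethenyl]oxy}silane | C=C(O[Si](C(C)C)(C(C)C)C(C)C)C1=C(C)CCCC1(C)C
A7 | alternative 3 | but-2-ynal | CC#CC=O
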